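By 3.00 min L in Monday's flask has stopped falling: its readings stay near 57.2% of its charge up to 8.00 min, within a scatter of 2 percentage points, although Q was charged at 3.6 equiv. I read that as Q being lost by a first-order path of its own, with L taking what it can meanwhile. So I carry one quantity: Monday's flask has 0.558 as its reach, the logarithm of charged L over L at the stop. Reach is the loss rate of L per L, summed over the whole run.

common to all: L 20 mM

|  | Q | remark | time |
|---|---|---|---|
| Monday's | 3.6 equiv | run made earlier |  |
| flask | 1.80 equiv |  | 40 min |

Monday's run (percent of the L charged)

| time / min | L / % | D / % | G / % |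
|---|---|---|---|
| 0.417 | 53 | 5 | 21 |
| 1.33 | 57 | 15 | 12 |
| 2.50 | 59 | 20 | 7 |
| 3.00 | 57 | 21 | 2 |
| 5.00 | 60 | 24 | 0 |
| 6.00 | 57 | 26 | 1 |
| 8.00 | 55 | 28 | 2 |

(readings scatter by 2 percentage points)



* conversion of L at 40 min
* amount of D at 40 min, in percent of the L charged

The new flask has the same L and half of Monday's Q, and two extreme versions of it can be solved at once. If L meets one Q at a time, reach goes with the Q charged: 0.279, so conversion is 24.3%. If L needs two Q at once, reach goes with the square: 0.139, so conversion is 13.0%. A mixture of both paths adds their reaches, so I expect conversion between these ends. Carried over unchanged, Monday's last D reading, a share 0.655 of the L consumed, puts D near 15.9% at the one-Q end; I hold that as a rough figure and not as a bound, since the share need not stay the same at the lower Q.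

The forecast, holding that “Q is lost quickly by a side path”, gives conversion 25% and D 19%, its conversion standing above my upper end.

The new flask gives conversion 21.3%, between my ends, and D 16.0%.

    L + Q → G (k = 1.90 L mol⁻¹ s⁻¹)
    L + 2 Q → Z (k = 34.0 L² mol⁻² s⁻¹)
    G → D (k = 0.00980 s⁻¹)
    Q → X (k = 0.320 s⁻¹)

Both extreme paths stand in the scheme, and Q is the limiting reagent of the new flask: at 40.0 min it has 0% of its charge left against 79% of L. A neighbouring flask takes 7.20 equiv of Q, twice Monday's. Its reach by the same reckoning runs from 1.12 to 2.23, so conversion runs from 67.2% to 89.3%. That flask gives conversion 78.6%, with Z at 47.4% and D at 31.2%.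

Readings and results are simulated from invented constants; scatter was added.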